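**Plan**
- Retrosynthesis: the two phenolic O–H bonds go back to aryl silyl ethers, then the benzene ring is cut at C1–C2 and C5–C6. This gives a four-carbon 1,1,2-tris(siloxy)butadiene (ring C2–C5) and a two-carbon alkynoate (ring C1 and C6, with the ester already attached).
- Enabling feature: on the benzene ring the ester-bearing C1 sits next to C2–OH and C3–OH, while C4–C6 carry only hydrogen. The ester carbon can therefore come from the α-carbon of a propiolate bonded to the ketal carbon of a 1,1,2-trioxygenated diene.
- Forward order: the diene is made from methyl vinylglycolate (saponification, bis-silylation, O-silylation of the dienolate). The octadecyl chain is joined to propiolic acid by esterification before any ring exists.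
- The only ring arises in the cycloaddition/silanol-loss step; acid hydrolysis of the two aryl silyl ethers ends the route.
- Stereochemistry: the target has no stereocentre and no double-bond isomerism, so nothing has to be set.

Key step: step 5

Remark: because the target is achiral, "single enantiomer" imposes no requirement; racemic 1 is used, and its one stereocentre is erased at the dienolate stage in step 3.

**Route**

Step 1
Reactants: 1 racemic methyl 2-hydroxybut-3-enoate
Product: 3 racemic 2-hydroxybut-3-enoic acid, via lithium 2-hydroxybut-3-enoate 2 (not isolated)
Conditions: LiOH·H2O (1.1 equiv), THF–H2O 3:1, 0 °C; then 1 M HCl to pH 2, NaCl-saturated, EtOAc extraction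
Reagents that add atoms: lithium hydroxide, [Li+].[OH-]
Why: Saponification (BAC2 ester hydrolysis) is fast for an α-hydroxy ester at 0 °C, and the carboxylate once formed resists α-deprotonation, so the vinyl group should not migrate into conjugation; C2 stays racemic.

Step 2
Reactants: 3 racemic 2-hydroxybut-3-enoic acid
Product: 4 racemic trimethylsilyl 2-(trimethylsiloxy)but-3-enoate
Conditions: TMSCl (2.3 equiv), Et3N (2.5 equiv), Et2O, 0 °C to rt; filtration under Ar, distillation
Reagents that add atoms: chlorotrimethylsilane, C[Si](C)(C)Cl
Why: Silylation of the alcohol and the carboxylic acid with a silyl chloride and amine base is the standard way to silyl α-siloxy esters, should give a distillable product and leaves the isolated alkene untouched.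

Step 3
Reactants: 4 racemic trimethylsilyl 2-(trimethylsiloxy)but-3-enoate
Product: 6 1,1,2-tris(trimethylsiloxy)buta-1,3-diene, via lithium dienolate 5 (not isolated)
Conditions: LiHMDS (1.1 equiv), THF, −78 °C; then TMSCl (1.2 equiv), −78 °C to rt; pentane, filtration, bulb-to-bulb distillation, stored cold under Ar
Reagents that add atoms: chlorotrimethylsilane, C[Si](C)(C)Cl
Why: Bis-silyl ketene acetal formation: the only acidic C–H of 4 (α to the silyl ester and allylic) is removed by the hindered amide and dienolate 5 is trapped on oxygen by the hard silyl chloride, as in the known conversion of silyl siloxyacetates into tris(siloxy)ethylenes; the C2 stereocentre is erased and the two identical groups on C1 leave no alkene geometry to control.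

Step 4
Reactants: 7 propiolic acid (1.5 equiv); 8 1-octadecanol
Product: 9 octadecyl propiolate
Conditions: p-TsOH·H2O (5 mol%), PhMe, reflux, Dean–Stark
Reagents that add atoms: none
Why: Fischer esterification driven by azeotropic removal of water; the terminal alkyne tolerates catalytic sulfonic acid and the primary fatty alcohol is unhindered.

Step 5
Reactants: 6 1,1,2-tris(trimethylsiloxy)buta-1,3-diene (2 equiv); 9 octadecyl propiolate
Product: 11 octadecyl 2,3-bis(trimethylsiloxy)benzoate, via cyclohexa-1,4-diene cycloadduct 10 (not isolated)
Conditions: PhMe, rt to 80 °C, sealed under Ar; volatiles removed under high vacuum, crude 11 carried on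
Reagents that add atoms: none
Why: Proposed new method: diene 6 and alkynoate 9 should combine in a polarised, asynchronous [4+2] cycloaddition in which the CH2 terminus of 6 attacks the β-carbon of 9 and the bis(siloxy) carbon then bonds to the ester-bearing carbon, so the six-membered ring is closed by intermolecular cycloaddition through arene bonds C5–C6 and C1–C2. Adduct 10 is a cyclohexa-1,4-diene with a silyl ketal at C2 and a doubly allylic CH2 at C5; ionisation of one siloxy group gives a siloxy-stabilised cyclohexadienyl cation (the arenium ion of 11 protonated para to the remaining ketal oxygen), which loses the C5 proton, expelling trimethylsilanol and leaving the benzene ring. The closest known reaction type is the Diels–Alder/aromatisation of 1,1-dioxygenated butadienes (ketene-acetal dienes) with alkynoates to give salicylates; the additional 2-siloxy group is the untested element. No stereocentre is formed, and since both groups on the ketal carbon are identical either may leave without changing the product. The selectivity needed is regiochemical (ester ortho to the ketal carbon rather than para to the 2-siloxy carbon); the two geminal donors should secure it by making the unhindered CH2 terminus the most nucleophilic diene carbon, outweighing the single 2-siloxy group, whose push falls on the crowded ketal carbon. Thermal, Lewis-acid-free conditions are chosen to disfavour open-chain Mukaiyama–Michael addition and [2+2] pathways, and the second equivalent of diene covers losses to the silanol released.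

Step 6
Reactants: 11 octadecyl 2,3-bis(trimethylsiloxy)benzoate
Product: 12 gentiside E (octadecyl 2,3-dihydroxybenzoate)
Conditions: 1 M aq. HCl, THF, 0 °C to rt
Reagents that add atoms: none
Why: Acid-catalysed hydrolysis of aryl trimethylsilyl ethers is rapid at room temperature, whereas the octadecyl benzoate is stable to dilute acid, and the acidic medium protects the free catechol from autoxidation.

**Compound list**
1 | racemic methyl 2-hydroxybut-3-enoate | C=CC(O)C(=O)OC | starting material
2 | lithium 2-hydroxybut-3-enoate (racemic) | C=CC(O)C(=O)[O-].[Li+] | intermediate
3 | racemic 2-hydroxybut-3-enoic acid | C=CC(O)C(=O)O | intermediate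
4 | racemic trimethylsilyl 2-(trimethylsiloxy)but-3-enoate | C=CC(O[Si](C)(C)C)C(=O)O[Si](C)(C)C | intermediate
5 | lithium 1,2-bis(trimethylsiloxy)buta-1,3-dien-1-olate | C=CC(O[Si](C)(C)C)=C([O-])O[Si](C)(C)C.[Li+] | intermediate
6 | 1,1,2-tris(trimethylsiloxy)buta-1,3-diene | C=CC(O[Si](C)(C)C)=C(O[Si](C)(C)C)O[Si](C)(C)C | intermediate
7 | propiolic acid | C#CC(=O)O | starting material
8 | 1-octadecanol | CCCCCCCCCCCCCCCCCCO | starting material
9 | octadecyl propiolate | C#CC(=O)OCCCCCCCCCCCCCCCCCC | intermediate
10 | octadecyl 5,6,6-tris(trimethylsiloxy)cyclohexa-1,4-diene-1-carboxylate | CCCCCCCCCCCCCCCCCCOC(=O)C1=CCC=C(O[Si](C)(C)C)C1(O[Si](C)(C)C)O[Si](C)(C)C | intermediate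
11 | octadecyl 2,3-bis(trimethylsiloxy)benzoate | CCCCCCCCCCCCCCCCCCOC(=O)c1cccc(O[Si](C)(C)C)c1O[Si](C)(C)C | intermediate
12 | gentiside E, octadecyl 2,3-dihydroxybenzoate | CCCCCCCCCCCCCCCCCCOC(=O)c1cccc(O)c1O | target

**Step count and risks**
Total steps: 6. Longest linear sequence: 5 (steps 1, 2, 3, 5, 6); step 4 is a one-step side branch.

Steps most likely to fail:

1. Step 5 (proposed new method). The cycloaddition may take the opposite orientation under the influence of the 2-siloxy group. The diene may also be consumed by open-chain conjugate addition, or by protodesilylation through the silanol released, so that little of the 2,3-dioxygenated ring forms. The fallback uses known chemistry and gives up the benzannulation. It sets out from 8, which is coupled with commercial 2,3-bis(benzyloxy)benzoic acid (EDC·HCl, DMAP, CH2Cl2, rt; Steglich-type esterification) to give octadecyl 2,3-bis(benzyloxy)benzoate F1. Hydrogenolysis (H2, Pd/C, EtOAc, rt) then removes both benzyl ethers, and the fallback comes back to the route at target 12.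

2. Step 3. Silyl transfer from the silyl ester to the amide base or to carbon may compete with O-silylation, or the very moisture-sensitive bis-silyl ketene acetal may hydrolyse or oligomerise during isolation. The fallback carries the methyl ester instead of the silyl ester and sets out from 1. O-Silylation (TMSCl, Et3N, Et2O) gives methyl 2-(trimethylsiloxy)but-3-enoate F2. LDA in THF at −78 °C gives lithium 1-methoxy-2-(trimethylsiloxy)buta-1,3-dien-1-olate F3, which TMSCl traps as the more robust mixed ketene acetal 1-methoxy-1,2-bis(trimethylsiloxy)buta-1,3-diene F4 (E/Z mixture at C1=C2, of no consequence). Heating F4 with 9 under the conditions of step 5 should give octadecyl 6-methoxy-5,6-bis(trimethylsiloxy)cyclohexa-1,4-diene-1-carboxylate F5, which is expected to aromatise by loss of methanol, the usual behaviour of 1-alkoxy-1-siloxybutadiene adducts. The fallback comes back to the route at 11; material in which the mixed ketal collapses to the dienone and tautomerises is the 2-phenol and converges on 12 in step 6.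

3. Step 4. Propiolic acid may decarboxylate, oligomerise or be lost by co-distillation during prolonged acid-catalysed reflux. The fallback forms the ester O–alkyl bond instead of the acyl–O bond and sets out from 8. Mesylation (MsCl, Et3N, CH2Cl2, 0 °C) gives octadecyl methanesulfonate F6, which alkylates caesium propiolate F7, generated in the flask from 7 and Cs2CO3 in DMF at rt to 40 °C. The fallback comes back to the route at 9.

**Further compounds**
F1 | step 5 | octadecyl 2,3-bis(benzyloxy)benzoate | CCCCCCCCCCCCCCCCCCOC(=O)c1cccc(OCc2ccccc2)c1OCc1ccccc1
F2 | step 3 | racemic methyl 2-(trimethylsiloxy)but-3-enoate | C=CC(O[Si](C)(C)C)C(=O)OC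
F3 | step 3 | lithium 1-methoxy-2-(trimethylsiloxy)buta-1,3-dien-1-olate | C=CC(O[Si](C)(C)C)=C([O-])OC.[Li+]
F4 | step 3 | 1-methoxy-1,2-bis(trimethylsiloxy)buta-1,3-diene | C=CC(O[Si](C)(C)C)=C(OC)O[Si](C)(C)C
F5 | step 3 | racemic octadecyl 6-methoxy-5,6-bis(trimethylsiloxy)cyclohexa-1,4-diene-1-carboxylate | CCCCCCCCCCCCCCCCCCOC(=O)C1=CCC=C(O[Si](C)(C)C)C1(OC)O[Si](C)(C)C
F6 | step 4 | octadecyl methanesulfonate | CCCCCCCCCCCCCCCCCCOS(C)(=O)=O
F7 | step 4 | caesium propiolate | C#CC(=O)[O-].[Cs+]
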